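**Retrosynthetic overview**
1. Cut the C5–O aryl ether and the left-hand pyranone (O1–C2 and C4–C4a) together: the target comes from a 6-hydroxy-7-O-protected 2-(2-phenylethyl)chromone, a chiral 2-iodocyclohexenone, CO and 4-phenyl-1-butyne.
2. The iodoenone comes from a 6-acetoxy-4,5-acetonide cyclohexenone, itself the β-elimination product of a cyclic α-ketol.
3. Key C–C bond C8–C8a: a carbene-generated acyl anion (Breslow intermediate) of one aldehyde adds to the other aldehyde of a 5-deoxy-hexodialdose, closing the carbocycle and setting C8.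
4. The dialdose comes from diacetone-D-mannose and allyl Grignard; mannose C2 and C3 become C6 and C7.
5. Ring order: right-hand chromone (made separately), then the carbocycle (key step), then the left-hand pyranone (last).

Assumption: the target is read as (5S,6S,7R,8S), i.e. 5,6-trans, 6,7-cis, 7,8-trans; locants C2–C8a in the text are those of the target's tetrahydrochromone ring; the allyl Grignard is drawn as adding anti (talo), and its epimer is carried along because that carbon becomes sp2 in step 4.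

**Route**

Step 1
Reactants: 1 2,3:5,6-di-O-isopropylidene-α-D-mannofuranose; 2 allylmagnesium bromide
Product: 3 1,2,3-trideoxy-5,6:8,9-di-O-isopropylidene-D-glycero-D-talo-non-1-enitol
Conditions: allylMgBr (3 equiv), THF, −20 °C to rt; aq. NH4Cl
Reagents that add atoms: none
Why: Grignard addition to the open aldehyde form of the lactol (the first equivalent deprotonates the anomeric OH) gives the chain-extended diol, whose new carbinol (future C5) is later erased, so its configuration does not matter.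

Step 2
Reactants: 3 1,2,3-trideoxy-5,6:8,9-di-O-isopropylidene-D-glycero-D-talo-non-1-enitol
Product: 4 1,2,3-trideoxy-5,6-O-isopropylidene-D-glycero-D-talo-non-1-enitol
Conditions: AcOH/H2O (7:3), rt
Reagents that add atoms: none
Why: Kinetically selective acetal hydrolysis removes the terminal dioxolane and leaves the internal one, exposing the terminal triol without touching any stereocentre.

Step 3
Reactants: 4 1,2,3-trideoxy-5,6-O-isopropylidene-D-glycero-D-talo-non-1-enitol
Product: 5 5-deoxy-2,3-O-isopropylidene-D-ribo-hexodialdo-1,4-furanose (lactol, anomer mixture)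
Conditions: OsO4 (2 mol %), NaIO4 (4.5 equiv), 2,6-lutidine, dioxane/H2O, rt
Reagents that add atoms: osmium tetroxide O=[Os](=O)(=O)=O (catalytic oxygen transfer), sodium periodate [Na+].[O-]I(=O)(=O)=O
Why: One-pot Malaprade glycol cleavage of the triol and Lemieux–Johnson cleavage of the vinyl group give the 1,6-dialdehyde, in which the C8 aldehyde is held as a furanose lactol by the C5 hydroxyl while the CH2CHO aldehyde (C8a) stays free, with C6 and C7 (mannose C2, C3) untouched.

Step 4
Reactants: 5 5-deoxy-2,3-O-isopropylidene-D-ribo-hexodialdo-1,4-furanose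
Product: 8 (4R,5R,6S)-6-acetoxy-4,5-(isopropylidenedioxy)cyclohex-2-en-1-one, via cyclic ketol 6 (not isolated), via ketol diacetate 7 (not isolated)
Conditions: 2-(pentafluorophenyl)-6,7-dihydro-5H-pyrrolo[2,1-c][1,2,4]triazol-2-ium tetrafluoroborate (20 mol %), Et3N, CH2Cl2 (0.02 M), rt; then Ac2O, DMAP, Et3N, 0 °C to rt
Reagents that add atoms: acetic anhydride CC(=O)OC(C)=O
Why: Proposed new method: the carbene adds to the only free aldehyde (C8a) to give a Breslow acyl-anion equivalent that closes onto the C8 aldehyde released from the lactol, a six-membered crossed benzoin joining two aldehyde carbons (closest known reaction: carbene-catalysed benzoin cyclisation of protected hexodialdoses to inososes), with the acceptor oxygen on the convex face anti to the C7–O bond of the cis-fused dioxolane so that the new C8–O is trans to C7–O (S), an outcome the epimerisable α-ketol can also reach by equilibration, after which in-pot acetylation caps C8–OH and E1cB loss of the C5 acetate locks the ketone as the conjugated enone.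

Step 5
Reactants: 8 (4R,5R,6S)-6-acetoxy-4,5-(isopropylidenedioxy)cyclohex-2-en-1-one
Product: 9 (4R,5R,6S)-6-acetoxy-2-iodo-4,5-(isopropylidenedioxy)cyclohex-2-en-1-one
Conditions: I2, pyridine/CH2Cl2 (1:1), 0 °C to rt
Reagents that add atoms: iodine II
Why: Johnson α-iodination of the enone (pyridine conjugate addition, enolate iodination, E1cB loss of pyridine) puts the coupling handle on C4a without touching C6–C8.

Step 6
Reactants: 10 1-(2-hydroxy-4,5-dimethoxyphenyl)ethanone; 11 ethyl 3-phenylpropanoate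
Product: 13 6,7-dimethoxy-2-(2-phenylethyl)chromen-4-one, via aryl 1,3-diketone 12 (not isolated)
Conditions: NaH, THF, reflux; then conc. HCl, AcOH, 100 °C
Reagents that add atoms: none
Why: Crossed Claisen condensation of the acetophenone enolate with the ester followed by acid-catalysed cyclodehydration of the o-hydroxyaryl 1,3-diketone gives the chromone (no stereocentres).

Step 7
Reactants: 13 6,7-dimethoxy-2-(2-phenylethyl)chromen-4-one
Product: 14 6,7-dihydroxy-2-(2-phenylethyl)chromen-4-one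
Conditions: BBr3 (4 equiv), CH2Cl2, −78 °C to rt; H2O
Reagents that add atoms: none
Why: Lewis-acid ether cleavage (BBr3 demethylation) frees both phenols.

Step 8
Reactants: 14 6,7-dihydroxy-2-(2-phenylethyl)chromen-4-one
Product: 15 6-hydroxy-7-(methoxymethoxy)-2-(2-phenylethyl)chromen-4-one
Conditions: MOMCl (1.05 equiv), iPr2NEt (1.2 equiv), CH2Cl2, 0 °C
Reagents that add atoms: chloromethyl methyl ether COCCl
Why: Williamson-type O-alkylation goes to the 7-OH because it is para to the pyranone carbonyl and therefore the phenol ionised by one equivalent of base, leaving the 6-OH free as the later nucleophile.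

Step 9
Reactants: 9 (4R,5R,6S)-6-acetoxy-2-iodo-4,5-(isopropylidenedioxy)cyclohex-2-en-1-one; 16 but-3-yn-1-ylbenzene (4-phenyl-1-butyne); 15 6-hydroxy-7-(methoxymethoxy)-2-(2-phenylethyl)chromen-4-one
Product: 19 (5S,6R,7R,8S)-8-acetoxy-6,7-(isopropylidenedioxy)-5-{[7-(methoxymethoxy)-4-oxo-2-(2-phenylethyl)chromen-6-yl]oxy}-2-(2-phenylethyl)-5,6,7,8-tetrahydrochromen-4-one, via alkynoyl enone 17 (not isolated), via aryloxy diketone enol 18 (not isolated)
Conditions: PdCl2(PPh3)2 (5 mol %), CuI (2 mol %), Et3N, CO (1 atm), THF, rt; then 15, K2CO3 (0.5 equiv), MeCN, rt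
Reagents that add atoms: carbon monoxide [C-]#[O+]
Why: Carbonylative Sonogashira coupling of the α-iodoenone gives a doubly activated alkylidene 1,3-dicarbonyl, the 6-phenoxide adds to C5 (oxa-Michael) on the face anti to the C6–O bond of the cis-fused dioxolane to set C5 (S, trans to C6–O), and the C8a enol oxygen then closes onto the ynone (6-endo-dig oxa-Michael) to give the γ-pyranone, which makes the aryloxy addition irreversible and lets any phenoxide added reversibly to the ynone carbon return.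

Step 10
Reactants: 19 (5S,6R,7R,8S)-8-acetoxy-6,7-(isopropylidenedioxy)-5-{[7-(methoxymethoxy)-4-oxo-2-(2-phenylethyl)chromen-6-yl]oxy}-2-(2-phenylethyl)-5,6,7,8-tetrahydrochromen-4-one
Product: 20 (5S,6S,7R,8S)-6,7,8-trihydroxy-5-{[7-hydroxy-4-oxo-2-(2-phenylethyl)chromen-6-yl]oxy}-2-(2-phenylethyl)-5,6,7,8-tetrahydrochromen-4-one (CNP0248258.1)
Conditions: HCl (1.25 M in MeOH), 0 °C to rt
Reagents that add atoms: none
Why: Acid-catalysed transacetalisation removes the acetonide and the MOM ether and acid methanolysis removes the C8 acetate, while the protonated pyranone disfavours ionisation at C5 and C8, so all four stereocentres are kept.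

**Compound list**

1 | 2,3:5,6-di-O-isopropylidene-α-D-mannofuranose | O[C@@H]1[C@H]2OC(C)(C)O[C@H]2[C@H](O1)[C@H]1COC(C)(C)O1 | starting material
2 | allylmagnesium bromide | C=CC[Mg]Br | starting material
3 | 1,2,3-trideoxy-5,6:8,9-di-O-isopropylidene-D-glycero-D-talo-non-1-enitol | C=CC[C@@H](O)[C@H]1OC(C)(C)O[C@H]1[C@H](O)[C@H]1COC(C)(C)O1 | intermediate
4 | 1,2,3-trideoxy-5,6-O-isopropylidene-D-glycero-D-talo-non-1-enitol | C=CC[C@@H](O)[C@H]1OC(C)(C)O[C@H]1[C@H](O)[C@H](O)CO | intermediate
5 | 5-deoxy-2,3-O-isopropylidene-D-ribo-hexodialdo-1,4-furanose (lactol, anomer mixture, C6 aldehyde free) | O=CC[C@@H]1[C@H]2OC(C)(C)O[C@H]2C(O)O1 | intermediate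
6 | (2S,3S,4R,5R)-2,5-dihydroxy-3,4-(isopropylidenedioxy)cyclohexan-1-one | O=C1C[C@@H](O)[C@H]2OC(C)(C)O[C@H]2[C@@H]1O | intermediate
7 | (2S,3R,4R,5R)-2,5-diacetoxy-3,4-(isopropylidenedioxy)cyclohexan-1-one | O=C1C[C@@H](OC(C)=O)[C@H]2OC(C)(C)O[C@H]2[C@@H]1OC(C)=O | intermediate
8 | (4R,5R,6S)-6-acetoxy-4,5-(isopropylidenedioxy)cyclohex-2-en-1-one | O=C1C=C[C@H]2OC(C)(C)O[C@H]2[C@@H]1OC(C)=O | intermediate
9 | (4R,5R,6S)-6-acetoxy-2-iodo-4,5-(isopropylidenedioxy)cyclohex-2-en-1-one | O=C1C(I)=C[C@H]2OC(C)(C)O[C@H]2[C@@H]1OC(C)=O | intermediate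
10 | 1-(2-hydroxy-4,5-dimethoxyphenyl)ethanone | CC(=O)c1cc(OC)c(OC)cc1O | starting material
11 | ethyl 3-phenylpropanoate | CCOC(=O)CCc1ccccc1 | starting material
12 | 1-(2-hydroxy-4,5-dimethoxyphenyl)-5-phenylpentane-1,3-dione | O=C(CC(=O)CCc1ccccc1)c1cc(OC)c(OC)cc1O | intermediate
13 | 6,7-dimethoxy-2-(2-phenylethyl)chromen-4-one | COc1cc2oc(CCc3ccccc3)cc(=O)c2cc1OC | intermediate
14 | 6,7-dihydroxy-2-(2-phenylethyl)chromen-4-one | Oc1cc2oc(CCc3ccccc3)cc(=O)c2cc1O | intermediate
15 | 6-hydroxy-7-(methoxymethoxy)-2-(2-phenylethyl)chromen-4-one | COCOc1cc2oc(CCc3ccccc3)cc(=O)c2cc1O | intermediate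
16 | but-3-yn-1-ylbenzene (4-phenyl-1-butyne) | C#CCCc1ccccc1 | starting material
17 | (4R,5R,6S)-6-acetoxy-4,5-(isopropylidenedioxy)-2-(5-phenylpent-2-ynoyl)cyclohex-2-en-1-one | O=C1C(C(=O)C#CCCc2ccccc2)=C[C@H]2OC(C)(C)O[C@H]2[C@@H]1OC(C)=O | intermediate
18 | enol form of (3S,4R,5R,6S)-6-acetoxy-3-{[7-(methoxymethoxy)-4-oxo-2-(2-phenylethyl)chromen-6-yl]oxy}-4,5-(isopropylidenedioxy)-2-(5-phenylpent-2-ynoyl)cyclohexan-1-one | OC1=C(C(=O)C#CCCc2ccccc2)[C@H](Oc2cc3c(=O)cc(CCc4ccccc4)oc3cc2OCOC)[C@H]2OC(C)(C)O[C@H]2[C@@H]1OC(C)=O | intermediate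
19 | (5S,6R,7R,8S)-8-acetoxy-6,7-(isopropylidenedioxy)-5-{[7-(methoxymethoxy)-4-oxo-2-(2-phenylethyl)chromen-6-yl]oxy}-2-(2-phenylethyl)-5,6,7,8-tetrahydrochromen-4-one | O=c1cc(CCc2ccccc2)oc2c1[C@H](Oc1cc3c(=O)cc(CCc4ccccc4)oc3cc1OCOC)[C@H]1OC(C)(C)O[C@H]1[C@@H]2OC(C)=O | intermediate
20 | (5S,6S,7R,8S)-6,7,8-trihydroxy-5-{[7-hydroxy-4-oxo-2-(2-phenylethyl)chromen-6-yl]oxy}-2-(2-phenylethyl)-5,6,7,8-tetrahydrochromen-4-one | O=c1cc(CCc2ccccc2)oc2c1[C@H](Oc1cc3c(=O)cc(CCc4ccccc4)oc3cc1O)[C@@H](O)[C@@H](O)[C@@H]2O | target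

**Step count and risks**

Total: 10 steps. Longest linear sequence: 7 steps (1, 2, 3, 4, 5, 9, 10 from compound 1); the phenol branch is 3 steps (6, 7, 8).

Most likely to fail:

Step 4. The β-alkoxy aldehyde may open by E1cB before the carbene engages it, the lactol may be a poor acceptor, or C8 may form cis to C7–O. The fallback sets out from 1 and comes back at 8; it closes the carbocycle by olefin metathesis and takes C8 unchanged from mannose C4. Wittig methylenation of 1 (Ph3PCH3Br, KN(SiMe3)2, THF) gives 1,2-dideoxy-3,4:6,7-di-O-isopropylidene-D-manno-hept-1-enitol F1. Acetylation (Ac2O, pyridine) gives its 5-O-acetate F2, and AcOH/H2O removes the terminal acetonide to give the 6,7-diol F3. NaIO4 then gives 2-O-acetyl-5,6-dideoxy-3,4-O-isopropylidene-D-arabino-hex-5-enose F4. Ester-tolerant Nozaki–Hiyama–Kishi vinylation (vinyl bromide, CrCl2, NiCl2 cat., DMF) gives the octa-1,7-dien-3-ol F5 as a carbinol mixture. Ring-closing metathesis with the second-generation Grubbs catalyst RuCl2(=CHPh)(H2IMes)(PCy3) gives the cyclohexenol F6, and Dess–Martin oxidation gives 8.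

Step 9. The carbonylation may give direct alkynylation, or the very electrophilic ynone may not survive palladium, amine and CO long enough for a clean phenoxide cascade. The fallback sets out from 8 and 16 and comes back at 17, which is then isolated and taken on to 19. Formylation of 16 (n-BuLi, then DMF) gives 5-phenylpent-2-ynal F7. A Morita–Baylis–Hillman reaction of 8 with F7 (DABCO or imidazole, aq. THF) gives the propargylic alcohol F8 as a carbinol mixture. Dess–Martin oxidation gives 17 free of metal and amine, and 17 is then treated with 15 and K2CO3 in MeCN at −20 °C to rt to give 19 by the same oxa-Michael and 6-endo closure.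

Step 10. Acid methanolysis of the acetate may be slow enough for solvolysis at C5 or C8, or dehydrative aromatisation, to compete. The fallback sets out from 19 and comes back at 20; it unmasks in two orthogonal stages and avoids protic acid. Transesterification (K2CO3 cat., MeOH, 0 °C) gives the C8 alcohol of 19 with acetonide and MOM retained F9. Me2BBr in CH2Cl2 at −78 °C then cleaves the acetonide and the MOM ether by chelation, and aqueous NaHCO3 work-up gives 20.

**Further compounds**

F1 | step 4 | 1,2-dideoxy-3,4:6,7-di-O-isopropylidene-D-manno-hept-1-enitol | C=C[C@H]1OC(C)(C)O[C@H]1[C@H](O)[C@H]1COC(C)(C)O1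
F2 | step 4 | 5-O-acetyl-1,2-dideoxy-3,4:6,7-di-O-isopropylidene-D-manno-hept-1-enitol | C=C[C@H]1OC(C)(C)O[C@H]1[C@H](OC(C)=O)[C@H]1COC(C)(C)O1
F3 | step 4 | 5-O-acetyl-1,2-dideoxy-3,4-O-isopropylidene-D-manno-hept-1-enitol | C=C[C@H]1OC(C)(C)O[C@H]1[C@H](OC(C)=O)[C@H](O)CO
F4 | step 4 | 2-O-acetyl-5,6-dideoxy-3,4-O-isopropylidene-D-arabino-hex-5-enose | C=C[C@H]1OC(C)(C)O[C@H]1[C@H](OC(C)=O)C=O
F5 | step 4 | 4-O-acetyl-1,2,7,8-tetradeoxy-5,6-O-isopropylidene-octa-1,7-dienitol (3-OH free, C3 epimers, other centres as in F4) | C=C[C@H]1OC(C)(C)O[C@H]1[C@H](OC(C)=O)C(O)C=C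
F6 | step 4 | 6-acetoxy-4,5-(isopropylidenedioxy)cyclohex-2-en-1-ol (C1 epimers, C4–C6 as in 8) | OC1C=C[C@H]2OC(C)(C)O[C@H]2[C@@H]1OC(C)=O
F7 | step 9 | 5-phenylpent-2-ynal | O=CC#CCCc1ccccc1
F8 | step 9 | (4R,5R,6S)-6-acetoxy-2-(1-hydroxy-5-phenylpent-2-yn-1-yl)-4,5-(isopropylidenedioxy)cyclohex-2-en-1-one (carbinol epimers) | O=C1C(C(O)C#CCCc2ccccc2)=C[C@H]2OC(C)(C)O[C@H]2[C@@H]1OC(C)=O
F9 | step 10 | (5S,6R,7S,8S)-8-hydroxy-6,7-(isopropylidenedioxy)-5-{[7-(methoxymethoxy)-4-oxo-2-(2-phenylethyl)chromen-6-yl]oxy}-2-(2-phenylethyl)-5,6,7,8-tetrahydrochromen-4-one | O=c1cc(CCc2ccccc2)oc2c1[C@H](Oc1cc3c(=O)cc(CCc4ccccc4)oc3cc1OCOC)[C@H]1OC(C)(C)O[C@H]1[C@@H]2O
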